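Which of the flasks, at 40 °C, 55 °C and 70 °C, holds the most open intermediate after 50 h?

| flask | starting material | solid partner | temperature | remark | time |
|---|---|---|---|---|---|
| Thursday's | 0.60 M | 0.67 equiv | 35 °C | run made earlier |  |
| Tuesday's | 0.60 M | 1.5 equiv | 55 °C | run made earlier |  |
| Sunday's | 1.2 M | 1 equiv | 35 °C | run made earlier |  |
| south-east | 0.60 M | 1.00 equiv | 70 °C |  | 50 h |
| south | 0.60 M | 1.00 equiv | 40 °C |  | 50 h |
| east | 0.60 M | 1.00 equiv | 55 °C |  | 50 h |

- the flask with the highest amount of open intermediate, in percent of the starting material charged ("all alike" if they lie within 1.5 percentage points) (south-east / south / east / all alike)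
- final open intermediate, as a percentage of the starting material charged, in south-east
- final open intermediate, as a percentage of the starting material charged, in south
- final open intermediate, as a percentage of the starting material charged, in east

- solid, in amounts per volume of the solution: solid partner
- steps that have been proposed: starting material <-> open intermediate; fresh partner -> second intermediate; open intermediate + second intermediate -> product; solid partner <-> fresh partner
- at the start none of the solid partner is in solution

| run | time / h | open intermediate / % | product / % |
|---|---|---|---|
| Thursday's | 15.0 | 2.9 | 0 |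
| Thursday's | 50.0 | 7.5 | 0 |
| Thursday's | 96.0 | 14.3 | 0 |
| Thursday's | 240 | 26.9 | 1.5 |
| Tuesday's | 10.0 | 17.3 | 1.7 |
| Tuesday's | 30.0 | 29.3 | 2.8 |
| Tuesday's | 48.0 | 30.5 | 6.6 |
| Tuesday's | 96.0 | 23.9 | 26.3 |
| Sunday's | 60.0 | 8.8 | 1.8 |
| Sunday's | 120 | 18.3 | 0 |
| Sunday's | 192 | 24.2 | 0 |
| Sunday's | 240 | 28.5 | 3.1 |

(scatter of a reading: 1 percentage point)

The open-intermediate columns give the reckoning. Thursday's run at 35 °C reads 14.3% at 96.0 h, a first-order constant k of 0.00149 h⁻¹. Sunday's run, at twice the concentration and with a different solid charge, reads about the same, 0.00153 h⁻¹, so the opening is taken as first order in starting material. The first row of Tuesday's run gives 0.0173 h⁻¹ at 55 °C, a factor of 11.6 over 35 °C.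

Spreading that factor evenly over the degrees gives 0.00275 h⁻¹ for south. Over 50 h this makes 0.137. This product k·t is the opening number, a Damköhler number.

Tuesday's run shows how to read it. At 48.0 h its opening number is 0.830, and the reading of 30.5% lies below that, so the rise has flattened. At 96.0 h the number is 1.66, open intermediate has fallen to 23.9%, and product has climbed to 26.3%.

My own reckoning follows. South's number lies below the 0.143 of Thursday's row at 96.0 h, and Thursday's run rises in a straight line up to that row, so south is put at about 13.7%. East, at 0.865, is close to Tuesday's number at 48.0 h, in a run with more solid partner, and is put at that reading, about 30.5%. South-east, at 5.44, lies beyond Tuesday's last row, so it is expected below that row's 23.9% by an amount the readings do not give. The reckoning therefore names east, above south.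

The forecast names east, with 14% in south, 30% in east and 8% in south-east, where “Most of the pool is probably consumed by 50 h”.

The flask with the most is east, at 30.2%, against 13.6% in south and 9.64% in south-east.

    starting material ⇌ open intermediate (K = 0.342, k = 0.00197 min⁻¹, Ea = 108 kJ mol⁻¹, ΔH = −37.0 kJ mol⁻¹)
    fresh partner → second intermediate (k = 0.00137 min⁻¹, Ea = 122 kJ mol⁻¹)
    open intermediate + second intermediate → product (k = 0.00526 M⁻¹ min⁻¹, Ea = 87.0 kJ mol⁻¹)
    solid partner ⇌ fresh partner, rate k4*(cs4 - [fresh partner]) while solid is left; crystals form when [fresh partner] > cs4 (solubility = 0.320 M, k = 0.0216 min⁻¹)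
    (constants at 70 °C)

In south-east the opening step alone, both ways together, relaxes with a half-life of 1.49 h, short against 50 h, and product stands at 57.2%. South, with its opening number of 0.137, holds 13.6%. Left for 500 h, the south flask reaches an opening number of 1.37 and holds less than that number reads, 36.5%.

(The runs are calculated with made-up constants; noise was put on by code.)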